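## Retrosynthetic overview
- Target ⇒ 3-O-tri(benzyl)galloyl 2,3-cis ester, made by Mitsunobu esterification with C3 inversion of the 2,3-trans flavan-3-ol, then global debenzylation.
- trans-Flavan-3-ol ⇒ 3-acetylchroman by Baeyer–Villiger (C3–C(O)CH3 to C3–OAc, retention) ⇒ 3-(1-silyloxyethyl)chroman.
- The chroman (the only ring formed) ⇒ inverse-demand oxa-Diels–Alder of an o-quinone methide (A ring, from a phloroglucinol salicyl alcohol) with an E-styrene (B ring).
- The styrene carries an allylic silyl ether from (R)-but-3-en-2-ol, whose stereocenter sets the cycloaddition face. A and B rings are bought as benzenoid precursors.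

Assumption: methyl 3,5-dihydroxy-4-methoxybenzoate, 2,4,6-trihydroxybenzaldehyde, (R)-but-3-en-2-ol and 3,4,5-tris(benzyloxy)benzoic acid are purchasable.

## Route

**Step 1**
Reactants: 1, methyl 3,5-dihydroxy-4-methoxybenzoate
Product: 2, methyl 3,5-bis(benzyloxy)-4-methoxybenzoate
Conditions: BnBr (2.5 equiv), K2CO3, DMF, 60 °C
Reagents that add atoms: benzyl bromide, BrCc1ccccc1 (two Bn groups)
Why: Williamson O-benzylation masks the 3',5'-OH as benzyl ethers removable in the last step; the 4-OMe is untouched.

**Step 2**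
Reactants: 2
Product: 3, 3,5-bis(benzyloxy)-4-methoxybenzaldehyde
Conditions: DIBAL-H (1.1 equiv), CH2Cl2, –78 °C
Reagents that add atoms: none
Why: DIBAL-H stops at the aluminium hemiacetal at low temperature, so the ester is reduced only to the aldehyde (hydride reduction).

**Step 3**
Reactants: 3
Product: 4, 1,3-bis(benzyloxy)-2-methoxy-5-vinylbenzene
Conditions: Ph3P+CH3 Br–, KOtBu, THF, 0 °C to rt
Reagents that add atoms: methylenetriphenylphosphorane, C=P(c1ccccc1)(c1ccccc1)c1ccccc1 (leaves CH2)
Why: Wittig methylenation converts the aldehyde to the styrene needed as a metathesis partner.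

**Step 4**
Reactants: 5, (R)-but-3-en-2-ol
Product: 6, (R)-tert-butyl(but-3-en-2-yloxy)dimethylsilane
Conditions: TBSCl, imidazole, CH2Cl2, 0 °C to rt
Reagents that add atoms: TBSCl, C[Si](C)(Cl)C(C)(C)C (leaves TBS)
Why: Silylation protects the alcohol as an ether that survives metathesis and the cycloaddition; the (R) stereocenter is not touched.

**Step 5**
Reactants: 4, styrene; 6, silyl ether (3 equiv)
Product: 7, tert-butyl({(2R,3E)-4-[3,5-bis(benzyloxy)-4-methoxyphenyl]but-3-en-2-yl}oxy)dimethylsilane
Conditions: Grubbs II (5 mol%), CH2Cl2, 40 °C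
Reagents that add atoms: none (ethylene is lost)
Why: Cross-metathesis of a type II styrene with a type I allylic ether gives the thermodynamic E-alkene, and the allylic stereocenter is untouched.

**Step 6**
Reactants: 8, 2,4,6-trihydroxybenzaldehyde
Product: 9, 2,4-bis(benzyloxy)-6-hydroxybenzaldehyde
Conditions: BnBr (2.0 equiv), K2CO3, MeCN, reflux
Reagents that add atoms: benzyl bromide, BrCc1ccccc1 (two Bn groups)
Why: The acidic 4-OH and one 2-OH are alkylated, while the remaining 2-OH is locked by hydrogen bonding to the CHO and stays free; this sets the 5,7-dioxygenation of the A ring.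

**Step 7**
Reactants: 9
Product: 10, 3,5-bis(benzyloxy)-2-(hydroxymethyl)phenol
Conditions: NaBH4, MeOH/THF, 0 °C; crude used at once
Reagents that add atoms: none
Why: Hydride reduction gives the o-hydroxybenzyl alcohol, which is the o-quinone methide precursor.

**Step 8**
Reactants: 10 (2 equiv); 7 (1 equiv)
Product: 11, tert-butyl{(1R)-1-[(2S,3S)-5,7-bis(benzyloxy)-2-[3,5-bis(benzyloxy)-4-methoxyphenyl]chroman-3-yl]ethoxy}dimethylsilane (2,3-trans)
Conditions: PhB(OH)2 (2 equiv), EtCO2H (cat.), toluene, 110 °C; diastereomers separated by silica chromatography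
Reagents that add atoms: none (the boronate releases the o-QM and PhB(OH)2 is not incorporated)
Why: The boronate releases the o-quinone methide, which undergoes an inverse-demand oxa-Diels–Alder [4+2] with the electron-rich styrene. The o-QM methylene carbon bonds to the alkene carbon bearing the side chain (C3) and oxygen bonds to the benzylic carbon (C2), and the E-alkene gives 2,3-trans stereospecifically. The (R)-allylic OTBS directs the o-QM to the face anti to OTBS (A-strain/Kishi-type model), giving the 2R,3S-type face as the major diastereomer, and the minor diastereomer is removed by chromatography.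

**Step 9**
Reactants: 11
Product: 12, (1R)-1-[(2S,3R)-5,7-bis(benzyloxy)-2-[3,5-bis(benzyloxy)-4-methoxyphenyl]chroman-3-yl]ethan-1-ol
Conditions: TBAF, THF, 0 °C to rt
Reagents that add atoms: none
Why: Fluoride cleaves the Si–O bond selectively; the benzyl and aryl ethers survive.

**Step 10**
Reactants: 12
Product: 13, 1-[(2S,3S)-5,7-bis(benzyloxy)-2-[3,5-bis(benzyloxy)-4-methoxyphenyl]chroman-3-yl]ethan-1-one
Conditions: Dess–Martin periodinane, NaHCO3, CH2Cl2, rt
Reagents that add atoms: none
Why: Oxidation of the secondary alcohol to the methyl ketone removes the pool stereocenter. The α-C3–H could epimerize, but the 2,3-trans arrangement is thermodynamically preferred, so the C2/C3 configuration is preserved.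

**Step 11**
Reactants: 13
Product: 14, (2R,3S)-5,7-bis(benzyloxy)-2-[3,5-bis(benzyloxy)-4-methoxyphenyl]chroman-3-yl acetate
Conditions: mCPBA, NaHCO3, CH2Cl2, 0 °C
Reagents that add atoms: mCPBA, OOC(=O)c1cccc(Cl)c1 (one O atom)
Why: Baeyer–Villiger oxidation migrates the secondary C3 in preference to methyl and with retention, so C3 becomes C3–OAc without any change of configuration.

**Step 12**
Reactants: 14
Product: 15, (2R,3S)-5,7-bis(benzyloxy)-2-[3,5-bis(benzyloxy)-4-methoxyphenyl]chroman-3-ol (trans, gallocatechin-type)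
Conditions: K2CO3, MeOH, rt
Reagents that add atoms: none
Why: Transesterification with methoxide removes the acetate with no stereochemical change.

**Step 13**
Reactants: 15; 16, 3,4,5-tris(benzyloxy)benzoic acid
Product: 17, (2R,3R)-5,7-bis(benzyloxy)-2-[3,5-bis(benzyloxy)-4-methoxyphenyl]chroman-3-yl 3,4,5-tris(benzyloxy)benzoate
Conditions: PPh3, DIAD, THF, 0 °C to rt
Reagents that add atoms: none (acid 16 is a reactant)
Why: Mitsunobu esterification proceeds by SN2 with inversion at C3, converting the 2,3-trans alcohol to the 2,3-cis galloyl ester (3R) in the step that installs the gallate.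

**Step 14**
Reactants: 17
Product: 18, 4'-O-methylepigallocatechin-3-O-gallate
Conditions: H2 (1 atm), Pd(OH)2/C, THF/MeOH 1:1, rt
Reagents that add atoms: none (H2 only)
Why: Hydrogenolysis cleaves all seven benzyl ethers (A ring 2, B ring 2, galloyl 3) while the aryl methyl ether, the ester and the stereocenters are unaffected.

## Compound list
1 | methyl 3,5-dihydroxy-4-methoxybenzoate | COC(=O)c1cc(O)c(OC)c(O)c1 | starting material
2 | methyl 3,5-bis(benzyloxy)-4-methoxybenzoate | COC(=O)c1cc(OCc2ccccc2)c(OC)c(OCc2ccccc2)c1 | intermediate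
3 | 3,5-bis(benzyloxy)-4-methoxybenzaldehyde | COc1c(OCc2ccccc2)cc(C=O)cc1OCc1ccccc1 | intermediate
4 | 1,3-bis(benzyloxy)-2-methoxy-5-vinylbenzene | COc1c(OCc2ccccc2)cc(C=C)cc1OCc1ccccc1 | intermediate
5 | (R)-but-3-en-2-ol | C[C@@H](O)C=C | starting material
6 | (R)-tert-butyl(but-3-en-2-yloxy)dimethylsilane | C[C@@H](O[Si](C)(C)C(C)(C)C)C=C | intermediate
7 | (R,E)-silyl ether dienophile | C[C@@H](O[Si](C)(C)C(C)(C)C)/C=C/c1cc(OCc2ccccc2)c(OC)c(OCc2ccccc2)c1 | intermediate
8 | 2,4,6-trihydroxybenzaldehyde | O=Cc1c(O)cc(O)cc1O | starting material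
9 | 2,4-bis(benzyloxy)-6-hydroxybenzaldehyde | O=Cc1c(O)cc(OCc2ccccc2)cc1OCc1ccccc1 | intermediate
10 | 3,5-bis(benzyloxy)-2-(hydroxymethyl)phenol | OCc1c(O)cc(OCc2ccccc2)cc1OCc1ccccc1 | intermediate
11 | 2,3-trans chroman TBS ether | COc1c(OCc2ccccc2)cc([C@H]2Oc3cc(OCc4ccccc4)cc(OCc4ccccc4)c3C[C@@H]2[C@@H](C)O[Si](C)(C)C(C)(C)C)cc1OCc1ccccc1 | intermediate
12 | 2,3-trans chroman secondary alcohol | COc1c(OCc2ccccc2)cc([C@H]2Oc3cc(OCc4ccccc4)cc(OCc4ccccc4)c3C[C@@H]2[C@@H](C)O)cc1OCc1ccccc1 | intermediate
13 | 3-acetylchroman | COc1c(OCc2ccccc2)cc([C@H]2Oc3cc(OCc4ccccc4)cc(OCc4ccccc4)c3C[C@@H]2C(C)=O)cc1OCc1ccccc1 | intermediate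
14 | chroman-3-yl acetate | COc1c(OCc2ccccc2)cc([C@H]2Oc3cc(OCc4ccccc4)cc(OCc4ccccc4)c3C[C@@H]2OC(C)=O)cc1OCc1ccccc1 | intermediate
15 | 2,3-trans chroman-3-ol | COc1c(OCc2ccccc2)cc([C@H]2Oc3cc(OCc4ccccc4)cc(OCc4ccccc4)c3C[C@@H]2O)cc1OCc1ccccc1 | intermediate
16 | 3,4,5-tris(benzyloxy)benzoic acid | OC(=O)c1cc(OCc2ccccc2)c(OCc2ccccc2)c(OCc2ccccc2)c1 | starting material
17 | perbenzylated 2,3-cis galloyl ester | COc1c(OCc2ccccc2)cc([C@H]2Oc3cc(OCc4ccccc4)cc(OCc4ccccc4)c3C[C@H]2OC(=O)c4cc(OCc5ccccc5)c(OCc5ccccc5)c(OCc5ccccc5)c4)cc1OCc1ccccc1 | intermediate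
18 | 4'-O-methylepigallocatechin-3-O-gallate | COc1c(O)cc([C@H]2Oc3cc(O)cc(O)c3C[C@H]2OC(=O)c2cc(O)c(O)c(O)c2)cc1O | target

## Step count
Total steps: 14. Longest linear sequence: 11 (1 → 2 → 3 → 4 → 7 → 11 → 12 → 13 → 14 → 15 → 17 → 18).

## Three steps most likely to fail
1. **Step 8 (o-QM cycloaddition):** yield or diastereoselectivity may be poor (o-QM oligomerization, acid-mediated C2 ionization, weak facial bias from a remote stereocenter). Fallback: change strategy to a non-cycloaddition assembly from (S)-benzyl glycidyl ether. Open it with lithiated 1,3,5-tris(benzyloxy)benzene/BF3, oxidize the primary alcohol, add the 3,5-bis(benzyloxy)-4-methoxyphenyl Grignard with chelation control to give the threo diol, then close the ring by Mitsunobu and continue from 15.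
2. **Step 11 (Baeyer–Villiger):** the very electron-rich arenes may be oxidized, or migration may be unselective. Fallback: degrade 13 differently by haloform oxidation to the C3 carboxylic acid, then Barton decarboxylative hydroxylation (PTOC ester, O2, hν), which should give the trans alcohol 15 because the C3 radical is trapped trans to the aryl group.
3. **Step 13 (Mitsunobu inversion):** elimination to a flav-2-ene or flav-3-ene, or incomplete inversion. Fallback: oxidize 15 to the flavan-3-one and reduce it with L-Selectride to the axial (cis) alcohol, then galloylate with 16 (DCC, DMAP).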